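**Plan**
1. Locants (target ring): C1 carbinol, C2 CMe2, C3=C4, C5(=CH2), C6, C7, C8=C9(Me), C10, C11. The cuts come in this order: the vanillate ester C–O bond, then C1–OH back to the C1 ketone, then the ring bond C10–C11.
2. Enabling feature: at the ketone level, C1(=O)–C11H2–C10H2–C9(Me)=C8 is a γ,δ-unsaturated ketone. C11 is its only enolisable carbon because C2 is quaternary, and C10 is the free terminus of the C8–C9–C10 allyl unit. The 11-membered carbocycle is therefore the CO2-extrusion product of a 13-membered allyl β-keto lactone (C11–CO–O–C10).
3. Further cuts: the lactone acyl–O bond (acylketene), C1–C11 (crossed Claisen), C10–O (allylic oxidation), C5=CH2 (Wittig), C3=C4 (HWE) and C6–C7 (dianion alkylation).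
4. Forward: the chain is joined in the order C6–C7, C3=C4, C5=CH2, C10–O, C1–C11. The 13-membered lactone ring arises first and is contracted to the 11-membered ring. Reduction, acylation and desilylation finish the route.
5. Stereochemistry: E-C3=C4 comes from the HWE step. E-C8=C9 comes from the E-selective SeO2 oxidation and is carried through the syn-η3-allyl intermediate. (R)-C1 comes from an (S)-Me-CBS reduction that distinguishes the large quaternary C2 flank from the small C11H2 flank.

Key step: step 7

Remark: the descriptor at the carbinol carbon of the given SMILES is read as R (O > C2 > C11 > H). The target ring locants above are used for all intermediates.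

**Step 1**
Reactants: 1 dimethyl (2-oxopropyl)phosphonate; 2 prenyl bromide (1-bromo-3-methylbut-2-ene)
Product: 3 dimethyl (6-methyl-2-oxohept-5-en-1-yl)phosphonate
Conditions: NaH, THF, 0 °C; n-BuLi, 0 °C; then 2, 0 °C to rt; 1 M HCl quench at 0 °C
Reagents that add atoms: none
Why: γ-Alkylation of a β-ketophosphonate dianion, in which the terminal, more basic carbanion is the more nucleophilic site and displaces the primary allylic bromide by SN2, so that C6–C7 forms without touching the phosphonate-bearing carbon.

**Step 2**
Reactants: 3 dimethyl (6-methyl-2-oxohept-5-en-1-yl)phosphonate; 4 methyl 2,2-dimethyl-3-oxopropanoate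
Product: 5 methyl (3E)-2,2,9-trimethyl-5-oxodeca-3,8-dienoate
Conditions: LiCl, i-Pr2NEt, MeCN, rt
Reagents that add atoms: none
Why: Horner–Wadsworth–Emmons olefination under Masamune–Roush conditions, in which the stabilised phosphonate anion adds reversibly to the non-enolisable neopentyl aldehyde and collapses to the E-enone (C3=C4), while the amine base spares the ester and avoids retro-Claisen loss of the formyl group.

**Step 3**
Reactants: 5 methyl (3E)-2,2,9-trimethyl-5-oxodeca-3,8-dienoate
Product: 6 methyl (3E)-2,2,9-trimethyl-5-methylidenedeca-3,8-dienoate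
Conditions: MePPh3Br, KHMDS, THF, 0 °C; then 5, 0 °C to rt
Reagents that add atoms: methyltriphenylphosphonium bromide C[P+](c1ccccc1)(c1ccccc1)c1ccccc1.[Br-]
Why: Wittig methylenation, in which the non-stabilised ylide adds 1,2 to the enone carbonyl and leaves the hindered α,α-dimethyl ester alone, giving the 2-substituted E-1,3-diene.

**Step 4**
Reactants: 6 methyl (3E)-2,2,9-trimethyl-5-methylidenedeca-3,8-dienoate
Product: 7 methyl (3E,8E)-10-hydroxy-2,2,9-trimethyl-5-methylidenedeca-3,8-dienoate
Conditions: SeO2 (cat.), t-BuOOH, CH2Cl2, 0 °C
Reagents that add atoms: tert-butyl hydroperoxide CC(C)(C)OO; selenium dioxide O=[Se]=O (catalytic oxygen carrier)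
Why: Catalytic SeO2 allylic oxidation (ene reaction followed by a [2,3]-shift) attacks the most electron-rich, trisubstituted alkene and hydroxylates the methyl group trans to the chain, as it does in myrcene-type trienes, which fixes E-C8=C9.

**Step 5**
Reactants: 7 methyl (3E,8E)-10-hydroxy-2,2,9-trimethyl-5-methylidenedeca-3,8-dienoate
Product: 8 tert-butyl (5E,10E)-12-hydroxy-4,4,11-trimethyl-7-methylidene-3-oxododeca-5,10-dienoate
Conditions: t-BuOAc, LiN(i-Pr)2 (4 equiv each), THF, −78 °C; then 7, −78 °C to rt; AcOH quench
Reagents that add atoms: tert-butyl acetate CC(=O)OC(C)(C)C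
Why: Crossed Claisen condensation, in which lithio tert-butyl acetate is stable up to room temperature, so an excess (which also takes up the OH proton and the acidic product) can be pushed onto the hindered, non-enolisable ester while the product stays protected as its enolate.

**Step 6**
Reactants: 8 tert-butyl (5E,10E)-12-hydroxy-4,4,11-trimethyl-7-methylidene-3-oxododeca-5,10-dienoate
Product: 10 (6E,11E)-5,5,12-trimethyl-8-methylidene-1-oxacyclotrideca-6,11-diene-2,4-dione, via acylketene 9 (not isolated)
Conditions: toluene (about 1 mM), reflux, syringe-pump addition, 4 Å molecular sieves in the condensate path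
Reagents that add atoms: none
Why: Thermal loss of tert-butanol from the tert-butyl β-keto ester gives the acylketene, which the primary allylic hydroxyl traps (acylketene macrolactonisation) to form a little-strained 13-membered ring under neutral conditions that spare the diene.

**Step 7**
Reactants: 10 (6E,11E)-5,5,12-trimethyl-8-methylidene-1-oxacyclotrideca-6,11-diene-2,4-dione
Product: 12 (3E,8E)-2,2,9-trimethyl-5-methylidenecycloundeca-3,8-dien-1-one, via palladium enolate 11 (not isolated)
Conditions: Pd2(dba)3 (5 mol %), PPh3 (25 mol %), toluene (about 1 mM), slow addition, 25 to 60 °C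
Reagents that add atoms: none
Why: Proposed new method: zerovalent palladium ionises the allylic C10–O bond of 10 (ring opening to an η3-allylpalladium β-keto carboxylate), CO2 is lost to give the palladium enolate 11 of the C1 ketone, and C11 then bonds to the unsubstituted allyl terminus C10 with release of the catalyst. The closest known reaction type is the palladium-catalysed decarboxylative allylation of acyclic allyl β-keto esters (the catalytic Carroll reaction), together with Tsuji–Trost macrocyclisation of β-keto ester/allylic ester pairs to eleven-membered carbocycles; what is untested is the ring-contracting use on a macrocyclic β-keto lactone. The eleven-membered ring closes in the endo mode with respect to the allyl unit (attack at the distal terminus C10, so that C8=C9 ends up in the ring), and the alternative 9-exo closure at the secondary terminus C8 is disfavoured by substitution and by medium-ring strain. No stereocentre is formed, and the E geometry of C8=C9 is carried over because the E-allyl ester gives the syn-η3-allyl, whose syn–anti exchange would need an η1 form bound at the secondary carbon C8. The step needs intramolecular rather than intermolecular recombination, C- rather than O-allylation and a single enolate: nucleophile and electrophile are generated one-to-one in the same molecule as a contact ion pair in toluene at high dilution without external base, O-allylation is reversible under the catalyst, and quaternary C2 leaves C11 as the only enolate carbon. The 1,3-diene and the ketone product should be inert to the neutral catalyst, and CO2 is the only helper group, which leaves by itself.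

**Step 8**
Reactants: 12 (3E,8E)-2,2,9-trimethyl-5-methylidenecycloundeca-3,8-dien-1-one
Product: 13 (1R,3E,8E)-2,2,9-trimethyl-5-methylidenecycloundeca-3,8-dien-1-ol
Conditions: (S)-Me-CBS oxazaborolidine premixed with BH3·SMe2 (1 equiv each), toluene, −40 °C; MeOH quench at −40 °C
Reagents that add atoms: none
Why: Corey–Bakshi–Shibata reduction, in which the ketone binds to the catalyst boron with the large quaternary C2 flank turned away, hydride reaches the face that gives the (R)-alcohol (the sense known for tert-alkyl methyl ketones with the S catalyst), and the preformed catalyst–borane complex keeps free borane away from the alkenes.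

**Step 9**
Reactants: 14 vanillic acid (4-hydroxy-3-methoxybenzoic acid)
Product: 16 4-[(tert-butyldimethylsilyl)oxy]-3-methoxybenzoic acid, via bis-silyl compound 15 (not isolated)
Conditions: TBSCl (2.2 equiv), imidazole, DMF, rt; then AcOH–THF–H2O, rt
Reagents that add atoms: tert-butyldimethylsilyl chloride CC(C)(C)[Si](C)(C)Cl
Why: Standard silylation of phenol and acid followed by selective hydrolysis of the labile silyl ester, which leaves the aryl silyl ether in place.

**Step 10**
Reactants: 13 (1R,3E,8E)-2,2,9-trimethyl-5-methylidenecycloundeca-3,8-dien-1-ol; 16 4-[(tert-butyldimethylsilyl)oxy]-3-methoxybenzoic acid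
Product: 18 (1R,3E,8E)-2,2,9-trimethyl-5-methylidenecycloundeca-3,8-dien-1-yl 4-[(tert-butyldimethylsilyl)oxy]-3-methoxybenzoate, via mixed anhydride 17 (not isolated)
Conditions: 16, 2,4,6-trichlorobenzoyl chloride, Et3N, toluene, rt; then 13, DMAP, toluene, 60 °C
Reagents that add atoms: 2,4,6-trichlorobenzoyl chloride O=C(Cl)c1c(Cl)cc(Cl)cc1Cl (its aroyl group is carried only by 17 and is lost again)
Why: Yamaguchi esterification, in which DMAP transfers the vanilloyl group from the mixed anhydride to the hindered neopentyl alcohol at the acyl carbon, so the C1–O bond and its configuration are untouched.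

**Step 11**
Reactants: 18 (1R,3E,8E)-2,2,9-trimethyl-5-methylidenecycloundeca-3,8-dien-1-yl 4-[(tert-butyldimethylsilyl)oxy]-3-methoxybenzoate
Product: 19 (1R,3E,8E)-2,2,9-trimethyl-5-methylidenecycloundeca-3,8-dien-1-yl 4-hydroxy-3-methoxybenzoate (target)
Conditions: TBAF, AcOH (1:1), THF, 0 °C
Reagents that add atoms: none
Why: Fluoride cleavage of the aryl silyl ether, buffered with acetic acid so that neither the hindered benzoate nor the acid- and base-sensitive diene is disturbed.

**Compound list**
1 | dimethyl (2-oxopropyl)phosphonate | CC(=O)CP(=O)(OC)OC | starting material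
2 | prenyl bromide | CC(C)=CCBr | starting material
3 | dimethyl (6-methyl-2-oxohept-5-en-1-yl)phosphonate | COP(=O)(OC)CC(=O)CCC=C(C)C | intermediate
4 | methyl 2,2-dimethyl-3-oxopropanoate | COC(=O)C(C)(C)C=O | starting material
5 | methyl (3E)-2,2,9-trimethyl-5-oxodeca-3,8-dienoate | COC(=O)C(C)(C)/C=C/C(=O)CCC=C(C)C | intermediate
6 | methyl (3E)-2,2,9-trimethyl-5-methylidenedeca-3,8-dienoate | COC(=O)C(C)(C)/C=C/C(=C)CCC=C(C)C | intermediate
7 | methyl (3E,8E)-10-hydroxy-2,2,9-trimethyl-5-methylidenedeca-3,8-dienoate | COC(=O)C(C)(C)/C=C/C(=C)CC/C=C(\C)CO | intermediate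
8 | tert-butyl (5E,10E)-12-hydroxy-4,4,11-trimethyl-7-methylidene-3-oxododeca-5,10-dienoate | CC(C)(C)OC(=O)CC(=O)C(C)(C)/C=C/C(=C)CC/C=C(\C)CO | intermediate
9 | acylketene, (5E,10E)-12-hydroxy-4,4,11-trimethyl-7-methylidenedodeca-1,5,10-triene-1,3-dione (not isolated) | O=C=CC(=O)C(C)(C)/C=C/C(=C)CC/C=C(\C)CO | intermediate
10 | (6E,11E)-5,5,12-trimethyl-8-methylidene-1-oxacyclotrideca-6,11-diene-2,4-dione | O=C1CC(=O)C(C)(C)/C=C/C(=C)CC/C=C(\C)CO1 | intermediate
11 | η1-allyl palladium O-enolate of the seco ketone, phosphine ligands omitted (not isolated) | C=C1O[Pd]C/C(C)=C/CCC(=C)/C=C/C1(C)C | intermediate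
12 | (3E,8E)-2,2,9-trimethyl-5-methylidenecycloundeca-3,8-dien-1-one | O=C1CC/C(C)=C/CCC(=C)/C=C/C1(C)C | intermediate
13 | (1R,3E,8E)-2,2,9-trimethyl-5-methylidenecycloundeca-3,8-dien-1-ol | C=C1/C=C/C(C)(C)[C@H](O)CC/C(C)=C/CC1 | intermediate
14 | vanillic acid | COc1cc(C(=O)O)ccc1O | starting material
15 | tert-butyldimethylsilyl 4-[(tert-butyldimethylsilyl)oxy]-3-methoxybenzoate (not isolated) | COc1cc(C(=O)O[Si](C)(C)C(C)(C)C)ccc1O[Si](C)(C)C(C)(C)C | intermediate
16 | 4-[(tert-butyldimethylsilyl)oxy]-3-methoxybenzoic acid | COc1cc(C(=O)O)ccc1O[Si](C)(C)C(C)(C)C | intermediate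
17 | 4-[(tert-butyldimethylsilyl)oxy]-3-methoxybenzoic 2,4,6-trichlorobenzoic anhydride (not isolated) | COc1cc(C(=O)OC(=O)c2c(Cl)cc(Cl)cc2Cl)ccc1O[Si](C)(C)C(C)(C)C | intermediate
18 | (1R,3E,8E)-2,2,9-trimethyl-5-methylidenecycloundeca-3,8-dien-1-yl 4-[(tert-butyldimethylsilyl)oxy]-3-methoxybenzoate | C=C1/C=C/C(C)(C)[C@H](OC(=O)c2ccc(O[Si](C)(C)C(C)(C)C)c(OC)c2)CC/C(C)=C/CC1 | intermediate
19 | (1R,3E,8E)-2,2,9-trimethyl-5-methylidenecycloundeca-3,8-dien-1-yl 4-hydroxy-3-methoxybenzoate | C=C1/C=C/C(C)(C)[C@H](OC(=O)c2ccc(O)c(OC)c2)CC/C(C)=C/CC1 | target

**Totals**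
Total step count: 11.
Longest linear sequence: 10 steps (steps 1–8, 10 and 11). Step 9 is a side branch.

**Steps most likely to fail**

1. Step 7 (ring contraction).
 - What may go wrong: after ionisation and CO2 loss, the enolate may be protonated, or the allyl unit may lose a β-hydride, faster than the strained eleven-membered ring closes. Ion pairs may also recombine between molecules and give oligomers.
 - Fallback (known chemistry): it sets out from 8, rejoins at 12, and also bypasses step 6. The allylic alcohol of 8 is acylated (ClCO2Me, pyridine, CH2Cl2, 0 °C) to tert-butyl (5E,10E)-12-[(methoxycarbonyl)oxy]-4,4,11-trimethyl-7-methylidene-3-oxododeca-5,10-dienoate F1.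
 - A classical Tsuji–Trost macrocyclisation with the stabilised β-keto ester nucleophile follows (Pd(PPh3)4, dppe, THF, reflux, slow addition; the liberated methoxide serves as base). It should give tert-butyl (4E,9E)-3,3,10-trimethyl-6-methylidene-2-oxocycloundeca-4,9-diene-1-carboxylate F2.
 - Heating F2 in wet DMSO at about 130 °C (loss of tert-butanol through the α-oxoketene, hydration, decarboxylation) removes the activating ester without acid and delivers 12.

2. Step 5 (crossed Claisen at a hindered ester).
 - What may go wrong: addition to the α,α-dimethyl ester may be slower than self-condensation of the enolate, and the product may suffer retro-Claisen cleavage on work-up.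
 - Fallback: it sets out from 7 and rejoins at 8. The C1–C11 bond is made at the aldehyde oxidation level instead. DIBAL-H (2.1 equiv, CH2Cl2, −78 °C; the neopentyl tetrahedral aluminate is stable) gives (3E,8E)-10-hydroxy-2,2,9-trimethyl-5-methylidenedeca-3,8-dienal F3.
 - F3 is homologated by the Roskamp reaction (tert-butyl diazoacetate, SnCl2 cat., CH2Cl2, rt; addition, 1,2-hydride shift, loss of N2) to 8.

3. Step 8 (asymmetric reduction).
 - What may go wrong: facial selectivity may be poor if the macrocycle conformation masks the size difference of the two flanks, and the 1,1-disubstituted diene terminus may undergo competing hydroboration.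
 - Fallback: it sets out from 12 and rejoins at 13. It is a biocatalytic reduction with an NADPH-dependent ketoreductase (short-chain dehydrogenase/reductase class), chosen from a panel for the (R)-alcohol, run with i-PrOH as hydride donor in buffer–DMSO at 30 °C.
 - The enzyme reads the quaternary versus methylene flanks and cannot touch C=C bonds. This fallback makes no compound outside the list (F0).

**Further compounds**
F1 | step 7 | tert-butyl (5E,10E)-12-[(methoxycarbonyl)oxy]-4,4,11-trimethyl-7-methylidene-3-oxododeca-5,10-dienoate | CC(C)(C)OC(=O)CC(=O)C(C)(C)/C=C/C(=C)CC/C=C(\C)COC(=O)OC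
F2 | step 7 | tert-butyl (4E,9E)-3,3,10-trimethyl-6-methylidene-2-oxocycloundeca-4,9-diene-1-carboxylate | CC(C)(C)OC(=O)C1C/C(C)=C/CCC(=C)/C=C/C(C)(C)C1=O
F3 | step 5 | (3E,8E)-10-hydroxy-2,2,9-trimethyl-5-methylidenedeca-3,8-dienal | O=CC(C)(C)/C=C/C(=C)CC/C=C(\C)CO
F0 | step 8 | none | none
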